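**Retrosynthetic overview**
- Target ⇒ C–O disconnection at the ring carbonyl carbon that lies between the benzoyl-bearing and the methyl-bearing carbons: last-step oxygen transfer to the one electrophilic ring C–H of a deoxy dienone.
- Deoxy dienone ⇒ two C–C disconnections at the quaternary carbon: double C-prenylation (alkylative dearomatisation) of a 2,4-dihydroxybenzophenone at the carbon between its two oxygens.
- Benzophenone ⇒ Friedel–Crafts benzoylation of 4-methylresorcinol.
- Ring order: the six-membered ring is never constructed. It is the benzene ring of 4-methylresorcinol, dearomatised in step 2 and raised to the trione level in step 3; the phenyl ring is bought.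

Assumption: the target has no stereocentre (the quaternary carbon carries two identical prenyl groups), so it is achiral and is made as the single compound drawn, in the dienol tautomer of the given SMILES.

**Step 1**
Reactants: 1 4-methylresorcinol; 2 benzoyl chloride (1.05 equiv)
Product: 3 (2,4-dihydroxy-5-methylphenyl)(phenyl)methanone
Conditions: AlCl3 (3 equiv), PhNO2, 0 to 60 °C; then ice/aq. HCl
Reagents that add atoms: none
Why: Friedel–Crafts acylation: C6 of 1 (para to one OH, ortho to the other) is the only unhindered doubly activated position, any O-benzoate formed first undergoes Fries rearrangement under AlCl3 to the same chelated ortho-hydroxy ketone, and that chelate deactivates the ring toward a second acylation; no stereocentre is formed.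

**Step 2**
Reactants: 3 (2,4-dihydroxy-5-methylphenyl)(phenyl)methanone; 4 prenyl bromide (2.2 equiv)
Product: 6 4-benzoyl-5-hydroxy-2-methyl-6,6-bis(3-methylbut-2-en-1-yl)cyclohexa-2,4-dien-1-one, via C3-monoprenyl ketone 5 (not isolated)
Conditions: 10% aq. KOH, 0 °C to rt, N2; then aq. HCl to pH 3
Reagents that add atoms: none
Why: Alkylative dearomatisation (double C-alkylation of a resorcinol dianion in water, where hydrogen bonding to the phenoxide oxygens favours C- over O-alkylation): C3, flanked by both oxygens, is the enolate-like carbon of the chelated 2,4-dihydroxyaryl ketone, so the first prenyl group gives 5 and the second enters the same carbon because the product is drained as its stabilised vinylogous-acid anion; the new quaternary carbon carries two identical prenyl groups and is not a stereocentre.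

**Step 3**
Reactants: 6 4-benzoyl-5-hydroxy-2-methyl-6,6-bis(3-methylbut-2-en-1-yl)cyclohexa-2,4-dien-1-one
Product: 8 2-benzoyl-3,5-dihydroxy-6-methyl-4,4-bis(3-methylbut-2-en-1-yl)cyclohexa-2,5-dien-1-one (target), via alkoxysulfonium zwitterion 7 (not isolated)
Conditions: DMSO (solvent), (PhO)2P(O)OH (10 mol %), 90 °C, Ar
Reagents that add atoms: dimethyl sulfoxide, CS(C)=O
Why: Proposed new method: a conjugate Kornblum-type oxidation in which dimethyl sulfoxide is both the neutral oxygen nucleophile and the oxidant – the phosphoric acid hydrogen-bonds the C1 carbonyl of neutral 6 (basic media are avoided because the anion of 6 is unreactive at this carbon), the sulfoxide oxygen adds to C3, the β-carbon of the enone and the only electrophilic C–H carbon, forming the C–O bond in alkoxysulfonium 7, the phosphate or the internal enolate removes an S–CH3 proton, and the ylide takes the C3 hydrogen through the five-membered Swern-type transition state, releasing dimethyl sulfide and leaving the new ring carbonyl of the enolised triketone; the closest known reaction types are the Kornblum oxidation, Swern-type alkoxysulfonium collapse and oxygen transfer from sulfoxides to acid-activated alkynes, none of which has been shown for the β-C–H of an enone, and no stereocentre remains in the product.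

**Compound list**
1 | 4-methylresorcinol (4-methylbenzene-1,3-diol) | Cc1ccc(O)cc1O | starting material
2 | benzoyl chloride | O=C(Cl)c1ccccc1 | starting material
3 | (2,4-dihydroxy-5-methylphenyl)(phenyl)methanone | Cc1cc(C(=O)c2ccccc2)c(O)cc1O | intermediate
4 | prenyl bromide (1-bromo-3-methylbut-2-ene) | CC(C)=CCBr | starting material
5 | [2,4-dihydroxy-5-methyl-3-(3-methylbut-2-en-1-yl)phenyl](phenyl)methanone, achiral | Cc1cc(C(=O)c2ccccc2)c(O)c(CC=C(C)C)c1O | intermediate
6 | 4-benzoyl-5-hydroxy-2-methyl-6,6-bis(3-methylbut-2-en-1-yl)cyclohexa-2,4-dien-1-one, achiral, chelated enol tautomer | CC1=CC(C(=O)c2ccccc2)=C(O)C(CC=C(C)C)(CC=C(C)C)C1=O | intermediate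
7 | alkoxysulfonium zwitterion: dimethylsulfonio-oxy group on C3 of 6, benzoyl group as exocyclic enolate (racemic at C3, transient) | C[S+](C)OC1C(C)=C(O)C(CC=C(C)C)(CC=C(C)C)C(=O)C1=C([O-])c1ccccc1 | intermediate
8 | 2-benzoyl-3,5-dihydroxy-6-methyl-4,4-bis(3-methylbut-2-en-1-yl)cyclohexa-2,5-dien-1-one, achiral | CC(C)=CCC1(CC=C(C)C)C(O)=C(C)C(=O)C(C(=O)c2ccccc2)=C1O | target

**Totals**
Total step count: 3. Longest linear sequence: 3 steps (1 → 3 → 6 → 8).

**Steps most likely to fail** (the route has only three steps, so all are listed, most risky first)

Step 3 is the proposed oxygen transfer. Dimethyl sulfoxide may be too weak a nucleophile for the push–pull dienone, and the acid may close a prenyl group onto an enol oxygen. The fallback uses known chemistry, gives up the late oxygenation and buys the third oxygen; it sets out from 2 and comes back at 8. Benzoyl chloride 2 acylates purchased 2-methylphloroglucinol (Cc1c(O)cc(O)cc1O) under AlCl3 in nitrobenzene to give (2,4,6-trihydroxy-3-methylphenyl)(phenyl)methanone F1. F1 is then doubly C-prenylated at its single unsubstituted ring carbon with 4 in 10% aq. KOH at 0 °C, the established alkylative dearomatisation of acylphloroglucinols. This gives 8 directly, after separation from the isomer alkylated at the methyl-bearing carbon.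

Step 2 is a known reaction class, but it is less documented for resorcinol ketones than for phloroglucinols. The second alkylation may go to oxygen or to the methyl-bearing carbon, and a third prenyl group may add to the anion of 6. The fallback replaces direct C-alkylation by O-alkylation followed by a [3,3] shift; it sets out from 3 and comes back at 6. Compound 3 is O-alkylated at its free 4-OH with methyl 2-methylbut-3-en-2-yl carbonate (COC(=O)OC(C)(C)C=C) and cat. Pd(PPh3)4 in THF, giving [2-hydroxy-5-methyl-4-(2-methylbut-3-en-2-yloxy)phenyl](phenyl)methanone F2. Aromatic Claisen rearrangement in toluene at 110 °C moves the group with allylic inversion to C3, directed between the oxygens by chelation-induced bond fixation, and gives 5, here isolated. The same O-alkylation of 5 gives [2-hydroxy-5-methyl-3-(3-methylbut-2-en-1-yl)-4-(2-methylbut-3-en-2-yloxy)phenyl](phenyl)methanone F3. Its Claisen rearrangement onto the already substituted C3 cannot rearomatise and ends at 6.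

Step 1 may stop at the O-benzoate if the Fries rearrangement is incomplete, or give some acylation between the hydroxyls. The fallback uses a nitrile electrophile, which cannot O-acylate; it sets out from 1 and comes back at 3. Houben–Hoesch reaction of 1 with benzonitrile (ZnCl2, dry HCl, Et2O, 0 °C) precipitates (2,4-dihydroxy-5-methylphenyl)(phenyl)methaniminium chloride F4. Hydrolysis of F4 in water at 100 °C gives 3.

**Further compounds**
F1 | step 3 | (2,4,6-trihydroxy-3-methylphenyl)(phenyl)methanone | Cc1c(O)cc(O)c(C(=O)c2ccccc2)c1O
F2 | step 2 | [2-hydroxy-5-methyl-4-(2-methylbut-3-en-2-yloxy)phenyl](phenyl)methanone | Cc1cc(C(=O)c2ccccc2)c(O)cc1OC(C)(C)C=C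
F3 | step 2 | [2-hydroxy-5-methyl-3-(3-methylbut-2-en-1-yl)-4-(2-methylbut-3-en-2-yloxy)phenyl](phenyl)methanone | Cc1cc(C(=O)c2ccccc2)c(O)c(CC=C(C)C)c1OC(C)(C)C=C
F4 | step 1 | (2,4-dihydroxy-5-methylphenyl)(phenyl)methaniminium chloride | Cc1cc(C(=[NH2+])c2ccccc2)c(O)cc1O.[Cl-]
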